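## Retrosynthetic overview

- Feature: in the six-membered carbocycle of the target (C1 ring ketone, C2 acyl, C3 enol OH, C4 prenyl, C5 enol OH, C6 OMe and prenyl) the quaternary C6 lies para to the C3 oxygen, and both carbons ortho to that oxygen, C2 and C4, are substituted.
- Key disconnection: the C6–CH2 bond of the C6 prenyl group, traced back to a prenyl ether on the C3 oxygen of a hexasubstituted benzene (dearomatising Claisen shift to C2 or C4, then Cope shift to C6, ring face set by a chiral Lewis acid chelated between the acyl and ether oxygens).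
- The C1 and C5 oxygens are carried as methyl ethers. 3,4,5-Trimethoxyphenol has its only free OH at the C3 oxygen, so no hydroxyls need to be told apart and no phenolate–ketone chelate can hold the catalyst on the wrong side. After dearomatisation these two OMe groups are vinylogous esters and hydrolyse, while the C6 OMe, then a tertiary alkyl ether, stays.
- Precursor: O-prenylation of the C3 hydroxyl ⇐ C4 prenyl by O-(1,1-dimethylallyl)ation and aromatic Claisen shift ⇐ C2 acyl by Friedel–Crafts acylation of 3,4,5-trimethoxyphenol.
- No ring is formed: the carbocycle is the benzene ring of the starting phenol.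

Key step: step 6

Remark: ring atoms are numbered C1 to C6 as in the target throughout. Helihumulone is written as the enol tautomer given by the target SMILES, and the triketone released in step 7 equilibrates to it.

Assumption: which antipode of the ligand leads to (R) at C6 cannot be predicted with certainty. It is to be fixed by one trial run, and the route is written for the antipode that gives (R).

## Route

Step 1
Reactants: 1 3,4,5-trimethoxyphenol; 2 3-phenylpropanoyl chloride
Product: 3 1-(6-hydroxy-2,3,4-trimethoxyphenyl)-3-phenylpropan-1-one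
Conditions: BF3·OEt2 (as solvent), 70 °C; then H2O
Reagents that add atoms: 3-phenylpropanoyl chloride, O=C(Cl)CCc1ccccc1
Why: Friedel–Crafts acylation (O-acylation, then Fries shift under BF3) should go ortho to the free hydroxyl, since the two ortho positions of 1 are equivalent and the para position carries OMe, and the ketone then deactivates the ring against a second acylation.

Step 2
Reactants: 4 2-methylbut-3-en-2-ol; 5 di-tert-butyl dicarbonate
Product: 6 tert-butyl 2-methylbut-3-en-2-yl carbonate
Conditions: n-BuLi, THF, 0 °C; then Boc2O, 0 °C to rt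
Reagents that add atoms: di-tert-butyl dicarbonate, CC(C)(C)OC(=O)OC(=O)OC(C)(C)C
Why: Acylation of the lithium alkoxide of the tertiary allylic alcohol by Boc2O (carbonate formation) should give the ionisable allyl partner for step 3.

Step 3
Reactants: 3 1-(6-hydroxy-2,3,4-trimethoxyphenyl)-3-phenylpropan-1-one; 6 tert-butyl 2-methylbut-3-en-2-yl carbonate
Product: 7 1-[2,3,4-trimethoxy-6-(2-methylbut-3-en-2-yloxy)phenyl]-3-phenylpropan-1-one
Conditions: Pd(PPh3)4 (3 mol%), THF, 0 °C to rt
Reagents that add atoms: tert-butyl 2-methylbut-3-en-2-yl carbonate, C=CC(C)(C)OC(=O)OC(C)(C)C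
Why: Tsuji–Trost O-allylation: Pd(PPh3)4 (zerovalent palladium) ionises 6 with loss of CO2, the tert-butoxide set free deprotonates the phenol, and the phenoxide should attack the more substituted terminus of the 1,1-dimethylallyl complex of divalent palladium under kinetic control at low temperature to give the tertiary aryl ether.

Step 4
Reactants: 7 1-[2,3,4-trimethoxy-6-(2-methylbut-3-en-2-yloxy)phenyl]-3-phenylpropan-1-one
Product: 9 1-[2-hydroxy-4,5,6-trimethoxy-3-(3-methylbut-2-en-1-yl)phenyl]-3-phenylpropan-1-one, via ortho-dienone 8 (not isolated)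
Conditions: PhMe, 120 °C (sealed tube)
Reagents that add atoms: none
Why: Aromatic Claisen rearrangement: the [3,3] shift should go to the only unsubstituted ortho carbon (C4), the allyl inversion turns the 1,1-dimethylallyl ether into a linear C-prenyl group, and tautomerisation of 8 restores the chelated phenol.

Step 5
Reactants: 9 1-[2-hydroxy-4,5,6-trimethoxy-3-(3-methylbut-2-en-1-yl)phenyl]-3-phenylpropan-1-one; 10 1-bromo-3-methylbut-2-ene
Product: 11 1-[2,3,4-trimethoxy-5-(3-methylbut-2-en-1-yl)-6-(3-methylbut-2-en-1-yloxy)phenyl]-3-phenylpropan-1-one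
Conditions: K2CO3, DMF, rt
Reagents that add atoms: 1-bromo-3-methylbut-2-ene, CC(C)=CCBr
Why: Williamson ether synthesis: with every ortho and para carbon of the phenoxide substituted, SN2 alkylation by the primary allylic bromide should occur on oxygen, and room temperature keeps the new ether from rearranging thermally.

Step 6
Reactants: 11 1-[2,3,4-trimethoxy-5-(3-methylbut-2-en-1-yl)-6-(3-methylbut-2-en-1-yloxy)phenyl]-3-phenylpropan-1-one
Product: 14 (4R)-3,4,5-trimethoxy-4,6-bis(3-methylbut-2-en-1-yl)-2-(3-phenylpropanoyl)cyclohexa-2,5-dien-1-one, via C2 ortho-dienone 12 (not isolated), via C4 ortho-dienone 13 (not isolated)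
Conditions: Co(OTf)2 (10 mol%), chiral N,N'-dioxide ligand from pipecolic acid and 2,6-diisopropylaniline with a propane-1,3-diyl bridge (11 mol%, the enantiomer that gives the (4R) product 14), ClCH2CH2Cl, 40 °C
Reagents that add atoms: none
Why: Proposed new method: Co(OTf)2 (divalent cobalt) carrying the chiral N,N'-dioxide ligand binds 11 through the ketone oxygen and the neighbouring prenyl ether oxygen, which weakens the O–CH2 bond and triggers a chair-like aromatic Claisen [3,3] shift to the acyl-bearing C2 (12) or to C4 (13), an ortho-dienone that cannot tautomerise because the carbon reached is quaternary, and its 1,1-dimethylallyl group then makes a Cope [3,3] shift to C6 and arrives through its CH2 terminus as a linear prenyl group. The closest known reaction type is the chiral N,N'-dioxide–metal triflate catalysed dearomatising Claisen and Claisen–Cope rearrangement of allyl naphthyl ethers that carry a chelating carbonyl group next to the ether oxygen, and the untested part is its transfer to a monocyclic, fully substituted phloroglucinol ether. No ring is closed, and the one skeletal bond formed is C6–CH2. The C6 stereocentre is set by the ligand, which decides over which ring face the out-of-plane O–CH2 bond of the chelated ether lies in the first shift, and the Cope step carries the allyl unit suprafacially along that same face, so 12 and 13 converge on one enantiomer of 14. Site selectivity is secured by the substrate, since C2 and C4 are substituted and only C6 can keep the allyl group, and the methyl ethers on the C1 and C5 oxygens prevent a phenolate–ketone chelate that would hold the metal away from the ether oxygen. What the step needs beyond that is for the catalyst-bound concerted path to outrun ionisation of the prenyl ether and the uncatalysed rearrangement, which the two-point binding at 40 °C is meant to secure, and the product, a cross-conjugated dienone flanked by two vinylogous esters, cannot rearomatise because C6 bears OMe and prenyl.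

Step 7
Reactants: 14 (4R)-3,4,5-trimethoxy-4,6-bis(3-methylbut-2-en-1-yl)-2-(3-phenylpropanoyl)cyclohexa-2,5-dien-1-one
Product: 16 helihumulone [(6R)-3,5-dihydroxy-6-methoxy-4,6-bis(3-methylbut-2-en-1-yl)-2-(3-phenylpropanoyl)cyclohexa-2,4-dien-1-one], via C5 methyl enol ether 15 (not isolated)
Conditions: LiOH, THF/H2O, 0 °C to rt; then 2 M HCl to pH 1, 40 °C
Reagents that add atoms: lithium hydroxide, [Li+].[OH-]; water, O
Why: Vinylogous ester hydrolysis by addition–elimination: hydroxide should attack C1, the β-carbon of both the ring enone and the acyl enone, and expel methoxide to give the stabilised enolate of 15, aqueous acid then hydrolyses the remaining β-methoxy enone at C5, while the C6 methoxy group is a plain tertiary alkyl ether and the quaternary C6 keeps its configuration.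

## Compound list

1 | 3,4,5-trimethoxyphenol | COc1cc(O)cc(OC)c1OC | starting material
2 | 3-phenylpropanoyl chloride | O=C(Cl)CCc1ccccc1 | starting material
3 | 1-(6-hydroxy-2,3,4-trimethoxyphenyl)-3-phenylpropan-1-one | COc1cc(O)c(C(=O)CCc2ccccc2)c(OC)c1OC | intermediate
4 | 2-methylbut-3-en-2-ol | C=CC(C)(C)O | starting material
5 | di-tert-butyl dicarbonate | CC(C)(C)OC(=O)OC(=O)OC(C)(C)C | starting material
6 | tert-butyl 2-methylbut-3-en-2-yl carbonate | C=CC(C)(C)OC(=O)OC(C)(C)C | intermediate
7 | 1-[2,3,4-trimethoxy-6-(2-methylbut-3-en-2-yloxy)phenyl]-3-phenylpropan-1-one | COc1cc(OC(C)(C)C=C)c(C(=O)CCc2ccccc2)c(OC)c1OC | intermediate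
8 | ortho-dienone of step 4, 3,4,5-trimethoxy-6-(3-methylbut-2-en-1-yl)-2-(3-phenylpropanoyl)cyclohexa-2,4-dien-1-one (racemic, not isolated) | COC1=C(OC)C(OC)=C(C(=O)CCc2ccccc2)C(=O)C1CC=C(C)C | intermediate
9 | 1-[2-hydroxy-4,5,6-trimethoxy-3-(3-methylbut-2-en-1-yl)phenyl]-3-phenylpropan-1-one | COc1c(CC=C(C)C)c(O)c(C(=O)CCc2ccccc2)c(OC)c1OC | intermediate
10 | 1-bromo-3-methylbut-2-ene | CC(C)=CCBr | starting material
11 | 1-[2,3,4-trimethoxy-5-(3-methylbut-2-en-1-yl)-6-(3-methylbut-2-en-1-yloxy)phenyl]-3-phenylpropan-1-one | COc1c(OC)c(C(=O)CCc2ccccc2)c(OCC=C(C)C)c(CC=C(C)C)c1OC | intermediate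
12 | C2 ortho-dienone, (6S)-3,4,5-trimethoxy-6-(2-methylbut-3-en-2-yl)-2-(3-methylbut-2-en-1-yl)-6-(3-phenylpropanoyl)cyclohexa-2,4-dien-1-one (not isolated) | C=CC(C)(C)[C@]1(C(=O)CCc2ccccc2)C(=O)C(CC=C(C)C)=C(OC)C(OC)=C1OC | intermediate
13 | C4 ortho-dienone, (6R)-3,4,5-trimethoxy-6-(2-methylbut-3-en-2-yl)-6-(3-methylbut-2-en-1-yl)-2-(3-phenylpropanoyl)cyclohexa-2,4-dien-1-one (not isolated) | C=CC(C)(C)[C@@]1(CC=C(C)C)C(=O)C(C(=O)CCc2ccccc2)=C(OC)C(OC)=C1OC | intermediate
14 | (4R)-3,4,5-trimethoxy-4,6-bis(3-methylbut-2-en-1-yl)-2-(3-phenylpropanoyl)cyclohexa-2,5-dien-1-one | CO[C@@]1(CC=C(C)C)C(OC)=C(C(=O)CCc2ccccc2)C(=O)C(CC=C(C)C)=C1OC | intermediate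
15 | C5 methyl enol ether, (6R)-3-hydroxy-5,6-dimethoxy-4,6-bis(3-methylbut-2-en-1-yl)-2-(3-phenylpropanoyl)cyclohexa-2,4-dien-1-one (not isolated) | CO[C@@]1(CC=C(C)C)C(=O)C(C(=O)CCc2ccccc2)=C(O)C(CC=C(C)C)=C1OC | intermediate
16 | helihumulone, (6R)-3,5-dihydroxy-6-methoxy-4,6-bis(3-methylbut-2-en-1-yl)-2-(3-phenylpropanoyl)cyclohexa-2,4-dien-1-one | CO[C@@]1(CC=C(C)C)C(=O)C(C(=O)CCc2ccccc2)=C(O)C(CC=C(C)C)=C1O | target

## Step count and risks

Total step count: 7. Longest linear sequence: 6 (steps 1, 3, 4, 5, 6, 7 from 3,4,5-trimethoxyphenol).

Steps most likely to fail: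

1. Step 6, the one step beyond known chemistry. The catalyst-bound concerted shift may lose to ionisation of the prenyl ether (dissociative migration or loss of the prenyl group) or to the uncatalysed rearrangement, and the metal may rest on the C1/C6 methoxy side of the ketone; either would give poor facial selectivity or low conversion. Fallback with known chemistry, setting out from 11: the ether is heated without catalyst in N,N-diethylaniline at about 150 °C (thermal Claisen–Cope rearrangement of an ortho-blocked aryl prenyl ether). This should pass through racemic C2 ortho-dienone F1 and racemic C4 ortho-dienone F2 to racemic dienone F3. Preparative HPLC on a chiral stationary phase (amylose tris(3,5-dimethylphenylcarbamate)) then separates the wanted enantiomer from (4S)-dienone F4, and the route is rejoined at 14.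

2. Step 7. Cleavage of the second enol ether at C5 may stall once the first hydrolysis has turned the ring into an enolate, and the acid stage may bring about cyclisation of a prenyl group onto an enol oxygen or loss of the C6 prenyl group with rearomatisation. Fallback, setting out from 14: the LiOH stage alone is run and 15 is isolated after careful acidification. The remaining methyl group is then removed by SN2 attack at the methyl carbon with NaSEt in DMF at 90 °C instead of by hydrolysis at the ring carbon, and acidic work-up brings the route back at 16.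

3. Step 3. The phenoxide may attack the less substituted allyl terminus, or the tertiary ether may equilibrate on palladium to the linear prenyl ether, which on heating in step 4 would place a 1,1-dimethylallyl group on C4; the chelated phenol may also react sluggishly. Fallback, setting out from 3: bromination at the only free ring position with NBS in MeCN at 0 °C should give 1-(3-bromo-2-hydroxy-4,5,6-trimethoxyphenyl)-3-phenylpropan-1-one F5. Stille coupling with tributyl(3-methylbut-2-enyl)stannane (Pd(PPh3)4, DMF, 90 °C) then attaches the linear prenyl group, and the route is rejoined at 9, making steps 2 to 4 unnecessary.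

Further compounds
F1 | step 6 | racemic 3,4,5-trimethoxy-6-(2-methylbut-3-en-2-yl)-2-(3-methylbut-2-en-1-yl)-6-(3-phenylpropanoyl)cyclohexa-2,4-dien-1-one | C=CC(C)(C)C1(C(=O)CCc2ccccc2)C(=O)C(CC=C(C)C)=C(OC)C(OC)=C1OC
F2 | step 6 | racemic 3,4,5-trimethoxy-6-(2-methylbut-3-en-2-yl)-6-(3-methylbut-2-en-1-yl)-2-(3-phenylpropanoyl)cyclohexa-2,4-dien-1-one | C=CC(C)(C)C1(CC=C(C)C)C(=O)C(C(=O)CCc2ccccc2)=C(OC)C(OC)=C1OC
F3 | step 6 | racemic 3,4,5-trimethoxy-4,6-bis(3-methylbut-2-en-1-yl)-2-(3-phenylpropanoyl)cyclohexa-2,5-dien-1-one | COC1(CC=C(C)C)C(OC)=C(C(=O)CCc2ccccc2)C(=O)C(CC=C(C)C)=C1OC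
F4 | step 6 | (4S)-3,4,5-trimethoxy-4,6-bis(3-methylbut-2-en-1-yl)-2-(3-phenylpropanoyl)cyclohexa-2,5-dien-1-one | CO[C@]1(CC=C(C)C)C(OC)=C(C(=O)CCc2ccccc2)C(=O)C(CC=C(C)C)=C1OC
F0 | step 7 | none | none
F5 | step 3 | 1-(3-bromo-2-hydroxy-4,5,6-trimethoxyphenyl)-3-phenylpropan-1-one | COc1c(Br)c(O)c(C(=O)CCc2ccccc2)c(OC)c1OC
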